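**Retrosynthetic overview**

- The feature the route rests on is ring A (C4a, C5, C6, C7, C8, C8a). O1 on C8a, the C5 oxygen and the C7 oxygen sit on alternate carbons around the acyl-bearing C4a, with the C6 and C8 methoxy groups between them. This is the print of a folded chain of methoxyacetate units.
- Last disconnection: the C5 methyl ether, taken back to the chelated 5-hydroxyflavone.
- Key disconnections: C4a–C8a (Claisen, ring A) and O1–C2 (phenoxide addition–elimination, ring C). Both are formed in one operation from a 3,4,5-trimethoxy-2-pyranone carrying a 2-oxo-3,4-dimethoxy-4-arylbutenyl chain at C6.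
- The chain is attached by C-acylation of the lithiated 6-methyl group of 3,4,5-trimethoxy-6-methyl-2-pyranone with the imidazolide of 3-(2,4-dimethoxyphenyl)-2,3-dimethoxyacrylic acid.
- Ring order: sacrificial pyranone (methoxyacetate self-Claisen, dianion acetylation, lactonisation), then ring A, then ring C. Ring B is bought as 2,4-dimethoxybenzoyl chloride.

Key step: step 10

Assumption: the tetrasubstituted enol ether made in step 6 is drawn as the E isomer (aryl trans to the carbonyl carbon). The Z isomer or a mixture would serve equally, because ring C closes by addition–elimination through an sp3 carbon.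

**Route**

Step 1
Reactants: 1 methyl methoxyacetate (2 equiv)
Product: 2 methyl 2,4-dimethoxy-3-oxobutanoate (racemic, keto–enol mixture)
Conditions: NaH (1.1 equiv per product), cat. MeOH, toluene, 0 to 70 °C; then cold 1 M HCl
Reagents that add atoms: none
Why: Self-Claisen condensation of an ester with two α-hydrogens, driven to completion by deprotonation of the β-keto ester formed.

Step 2
Reactants: 2 methyl 2,4-dimethoxy-3-oxobutanoate; 3 N-methoxy-N-methylacetamide
Product: 4 methyl 2,4-dimethoxy-3,5-dioxohexanoate (mixture of diastereomers and enol forms)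
Conditions: LiN(iPr)2 (2.2 equiv), THF, −78 to 0 °C; then 3, −78 to 0 °C; aq. HCl
Reagents that add atoms: none
Why: Weiler-type dianion acylation, in which the more reactive γ-carbanion of the β-keto ester dianion attacks the Weinreb amide and the chelated tetrahedral adduct prevents over-addition.

Step 3
Reactants: 4 methyl 2,4-dimethoxy-3,5-dioxohexanoate
Product: 5 4-hydroxy-3,5-dimethoxy-6-methyl-2H-pyran-2-one
Conditions: DBU (1.2 equiv), toluene, reflux; then 1 M HCl
Reagents that add atoms: none
Why: Base-mediated lactonisation of a 3,5-dioxo ester, in which the C5 enol oxygen attacks the ester with loss of methanol, as in the formation of triacetic acid lactones.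

Step 4
Reactants: 5 4-hydroxy-3,5-dimethoxy-6-methyl-2H-pyran-2-one
Product: 6 3,4,5-trimethoxy-6-methyl-2H-pyran-2-one
Conditions: Me2SO4 (1.2 equiv), K2CO3, acetone, reflux
Reagents that add atoms: dimethyl sulfate, COS(=O)(=O)OC
Why: O-Methylation of the acidic 4-hydroxy-2-pyranone with a hard methylating agent, which should favour the 4-methoxy-2-pyranone over the 2-methoxy-4-pyranone isomer.

Step 5
Reactants: 1 methyl methoxyacetate (2.1 equiv); 7 2,4-dimethoxybenzoyl chloride
Product: 8 methyl 3-(2,4-dimethoxyphenyl)-2-methoxy-3-oxopropanoate (racemic)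
Conditions: LiN(iPr)2 (2.1 equiv), THF, −78 °C; then 7, −78 to −20 °C; aq. NH4Cl
Reagents that add atoms: none
Why: Crossed Claisen C-acylation of a preformed lithium ester enolate by an aroyl chloride, with the second equivalent of enolate taking up the acidic proton of the β-keto ester.

Step 6
Reactants: 8 methyl 3-(2,4-dimethoxyphenyl)-2-methoxy-3-oxopropanoate
Product: 9 methyl (2E)-3-(2,4-dimethoxyphenyl)-2,3-dimethoxyprop-2-enoate
Conditions: KN(SiMe3)2 (1.1 equiv), THF–DMPU, −78 °C; Me2SO4 (1.3 equiv), −78 to 0 °C
Reagents that add atoms: dimethyl sulfate, COS(=O)(=O)OC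
Why: O-Alkylation of a β-keto ester enolate, favoured by the potassium counter-ion, the dipolar aprotic cosolvent, the hard sulfate electrophile and the fully substituted α-carbon.

Step 7
Reactants: 9 methyl (2E)-3-(2,4-dimethoxyphenyl)-2,3-dimethoxyprop-2-enoate
Product: 10 (2E)-3-(2,4-dimethoxyphenyl)-2,3-dimethoxyprop-2-enoic acid
Conditions: LiOH·H2O (3 equiv), THF–MeOH–H2O, 40 °C; then 1 M HCl to pH 3–4 at 0 °C
Reagents that add atoms: lithium hydroxide, [Li+].[OH-] (the hydroxide oxygen becomes the carboxyl OH)
Why: Saponification of a methyl ester, to which the base-stable enol ether is inert, followed by cold and brief acidification that should spare the enol ether.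

Step 8
Reactants: 10 (2E)-3-(2,4-dimethoxyphenyl)-2,3-dimethoxyprop-2-enoic acid
Product: 11 (2E)-3-(2,4-dimethoxyphenyl)-1-(1H-imidazol-1-yl)-2,3-dimethoxyprop-2-en-1-one
Conditions: 1,1'-carbonyldiimidazole (1.1 equiv), CH2Cl2, rt; cold-water wash, dried, used crude
Reagents that add atoms: 1,1'-carbonyldiimidazole, O=C(n1ccnc1)n1ccnc1
Why: Acid activation as the N-acylimidazole under neutral conditions, which avoids the hydrogen chloride that an acid chloride preparation would bring to the enol ether.

Step 9
Reactants: 6 3,4,5-trimethoxy-6-methyl-2H-pyran-2-one; 11 (2E)-3-(2,4-dimethoxyphenyl)-1-(1H-imidazol-1-yl)-2,3-dimethoxyprop-2-en-1-one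
Product: 12 6-[(3E)-4-(2,4-dimethoxyphenyl)-3,4-dimethoxy-2-oxobut-3-en-1-yl]-3,4,5-trimethoxy-2H-pyran-2-one
Conditions: 6, LiN(SiMe3)2 (2.2 equiv), THF, −78 °C; then 11 in THF, −78 to −30 °C; AcOH quench
Reagents that add atoms: none
Why: Claisen-type C-acylation of the vinylogous enolate of a 6-methyl-2-pyranone by an acyl imidazolide, with the 6-methyl group the only acidic site since C3 and C5 are blocked, and the second equivalent of base holding the more acidic product as its enolate.

Step 10
Reactants: 12 6-[(3E)-4-(2,4-dimethoxyphenyl)-3,4-dimethoxy-2-oxobut-3-en-1-yl]-3,4,5-trimethoxy-2H-pyran-2-one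
Product: 15 2-(2,4-dimethoxyphenyl)-5-hydroxy-3,6,7,8-tetramethoxy-4H-chromen-4-one, via ring-opened keto ester 13 (not isolated), via dihydroxyphenyl enone 14 (not isolated)
Conditions: Mg(OMe)2 (4 equiv), MeOH, reflux; then cold 1 M HCl
Reagents that add atoms: none
Why: Magnesium-bound methoxide adds to the lactone carbonyl of 12 and opens the pyranone to the methyl ester 13, whose (2Z)-alkene keeps the ester cis to the chain while ketonisation at the former pyranone C5 frees rotation about the bond to the new ketone. The magnesium-chelated enolate of the methylene between the two ketones (future C4a) attacks the ester carbon (future C8a) in a 6-exo-trig Claisen condensation, and loss of methoxide followed by enolisation gives the aromatic 2,6-dihydroxy-3,4,5-trimethoxyphenyl ketone 14, which is ring A. One of its two phenoxides then adds 6-endo-trig to the β-carbon of the β-methoxy enone and methoxide is expelled (addition–elimination, O1 to C2), closing ring C as the chelated 5-hydroxychromone. The closest known reaction type is the Mg(OMe)2-induced ring opening and Claisen cyclisation of 6-(2-oxoalkyl)-4-methoxy-2-pyranones to acylphloroglucinols, joined to the usual closure of o-hydroxyaryl β-alkoxyvinyl ketones to chromones. No stereocentre is formed. The step needs Claisen rather than aldol folding and carbon rather than oxygen attack by the chain enolate: the possible aldol donors are methoxy-bearing carbons whose adducts cannot aromatise and so revert, magnesium chelation of the 1,3-dicarbonyl enolate favours C-acylation, and the twofold symmetry of ring A in 14 makes the choice of phenoxide irrelevant.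

Step 11
Reactants: 15 2-(2,4-dimethoxyphenyl)-5-hydroxy-3,6,7,8-tetramethoxy-4H-chromen-4-one
Product: 16 2-(2,4-dimethoxyphenyl)-3,5,6,7,8-pentamethoxy-4H-chromen-4-one
Conditions: Me2SO4 (3 equiv), K2CO3 (5 equiv), acetone, reflux
Reagents that add atoms: dimethyl sulfate, COS(=O)(=O)OC
Why: Williamson-type O-methylation of the hydrogen-bonded 5-hydroxyl of a flavone, which needs excess reagent and prolonged heating.

**Compound list**

1 | methyl methoxyacetate | COCC(=O)OC | starting material
2 | methyl 2,4-dimethoxy-3-oxobutanoate (racemic) | COCC(=O)C(OC)C(=O)OC | intermediate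
3 | N-methoxy-N-methylacetamide | CC(=O)N(C)OC | starting material
4 | methyl 2,4-dimethoxy-3,5-dioxohexanoate (diastereomer and enol mixture) | CC(=O)C(OC)C(=O)C(OC)C(=O)OC | intermediate
5 | 4-hydroxy-3,5-dimethoxy-6-methyl-2H-pyran-2-one | Cc1oc(=O)c(OC)c(O)c1OC | intermediate
6 | 3,4,5-trimethoxy-6-methyl-2H-pyran-2-one | Cc1oc(=O)c(OC)c(OC)c1OC | intermediate
7 | 2,4-dimethoxybenzoyl chloride | COc1ccc(C(=O)Cl)c(OC)c1 | starting material
8 | methyl 3-(2,4-dimethoxyphenyl)-2-methoxy-3-oxopropanoate (racemic) | COC(=O)C(OC)C(=O)c1ccc(OC)cc1OC | intermediate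
9 | methyl (2E)-3-(2,4-dimethoxyphenyl)-2,3-dimethoxyprop-2-enoate | COC(=O)/C(OC)=C(\OC)c1ccc(OC)cc1OC | intermediate
10 | (2E)-3-(2,4-dimethoxyphenyl)-2,3-dimethoxyprop-2-enoic acid | OC(=O)/C(OC)=C(\OC)c1ccc(OC)cc1OC | intermediate
11 | (2E)-3-(2,4-dimethoxyphenyl)-1-(1H-imidazol-1-yl)-2,3-dimethoxyprop-2-en-1-one | O=C(/C(OC)=C(\OC)c1ccc(OC)cc1OC)n1ccnc1 | intermediate
12 | 6-[(3E)-4-(2,4-dimethoxyphenyl)-3,4-dimethoxy-2-oxobut-3-en-1-yl]-3,4,5-trimethoxy-2H-pyran-2-one | COc1ccc(/C(OC)=C(\OC)C(=O)Cc2oc(=O)c(OC)c(OC)c2OC)c(OC)c1 | intermediate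
13 | methyl (2Z,8E)-9-(2,4-dimethoxyphenyl)-2,3,4,8,9-pentamethoxy-5,7-dioxonona-2,8-dienoate (C4 racemic, not isolated) | COC(=O)/C(OC)=C(OC)\C(OC)C(=O)CC(=O)/C(OC)=C(\OC)c1ccc(OC)cc1OC | intermediate
14 | (2E)-1-(2,6-dihydroxy-3,4,5-trimethoxyphenyl)-3-(2,4-dimethoxyphenyl)-2,3-dimethoxyprop-2-en-1-one (not isolated) | COc1ccc(/C(OC)=C(\OC)C(=O)c2c(O)c(OC)c(OC)c(OC)c2O)c(OC)c1 | intermediate
15 | 2-(2,4-dimethoxyphenyl)-5-hydroxy-3,6,7,8-tetramethoxy-4H-chromen-4-one | COc1ccc(-c2oc3c(OC)c(OC)c(OC)c(O)c3c(=O)c2OC)c(OC)c1 | intermediate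
16 | 2-(2,4-dimethoxyphenyl)-3,5,6,7,8-pentamethoxy-4H-chromen-4-one | COc1ccc(-c2oc3c(OC)c(OC)c(OC)c(OC)c3c(=O)c2OC)c(OC)c1 | target

**Step count**

Total: 11 steps. Longest linear sequence: 7 steps (steps 1–4, then 9–11; the branch through steps 5–8 and 9–11 is equally long).

**Steps most likely to fail**

Step 10. After ring opening, the enolate oxygen of the chain may add to the β-methoxy enone before the carbon–carbon bond forms, closing a 4-pyranone. Methoxide may also cleave the 1,3-dicarbonyl unit by retro-Claisen reaction, or exchange at the enol ether may divert material. The fallback separates the two ring closures and keeps the enone out of the basic medium.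
- It sets out from 6 and 1. The lithiated methyl group of 6 (LiN(SiMe3)2, THF, −78 °C) would be acylated by ester 1 to give 3,4,5-trimethoxy-6-(3-methoxy-2-oxopropyl)-2H-pyran-2-one F1.
- Mg(OMe)2 folding of F1, now with a plain 2-oxoalkyl chain as in the precedented cases, should give 1-(2,6-dihydroxy-3,4,5-trimethoxyphenyl)-2-methoxyethan-1-one F2.
- Allan–Robinson condensation of F2 with 2,4-dimethoxybenzoic anhydride F3 (from 7 and sodium 2,4-dimethoxybenzoate) and sodium 2,4-dimethoxybenzoate at about 180 °C would build ring C and aroylate the second phenol. This gives 2-(2,4-dimethoxyphenyl)-3,6,7,8-tetramethoxy-4-oxo-4H-chromen-5-yl 2,4-dimethoxybenzoate F4.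
- Hydrolysis of this ester with KOH in aqueous ethanol returns to the route at 15.

Step 9. Proton transfer from the acidic product to the lithiated pyranone, attack of the carbanion at the β-carbon of the acrylate instead of the carbonyl, or O-acylation may stop the acylation at low conversion. The fallback replaces acylation by aldol addition and oxidation.
- It sets out from 9. Reduction with iBu2AlH (CH2Cl2, −78 °C) would give (2E)-3-(2,4-dimethoxyphenyl)-2,3-dimethoxyprop-2-en-1-ol F5, and MnO2 oxidation would give (2E)-3-(2,4-dimethoxyphenyl)-2,3-dimethoxyprop-2-enal F6.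
- Addition of lithiated 6 (LiN(SiMe3)2, 1.1 equiv, THF, −78 °C) to F6 should give racemic 6-[(3E)-4-(2,4-dimethoxyphenyl)-2-hydroxy-3,4-dimethoxybut-3-en-1-yl]-3,4,5-trimethoxy-2H-pyran-2-one F7.
- Oxidation of F7 with Dess–Martin periodinane buffered with NaHCO3 returns to the route at 12.

Step 6. Methylation of the ambident enolate at carbon instead of oxygen would build a quaternary centre and consume the β-keto ester. The fallback reverses the polarity at the ketone carbon.
- It sets out from 8. Vilsmeier-type chlorination ((COCl)2, DMF, CH2Cl2) would give methyl 3-chloro-3-(2,4-dimethoxyphenyl)-2-methoxyprop-2-enoate F8 as a mixture of geometrical isomers.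
- Addition–elimination with NaOMe in MeOH at 0 °C to rt replaces chloride by methoxide and returns to the route at 9.

**Further compounds**

F1 | step 10 | 3,4,5-trimethoxy-6-(3-methoxy-2-oxopropyl)-2H-pyran-2-one | COCC(=O)Cc1oc(=O)c(OC)c(OC)c1OC
F2 | step 10 | 1-(2,6-dihydroxy-3,4,5-trimethoxyphenyl)-2-methoxyethan-1-one | COCC(=O)c1c(O)c(OC)c(OC)c(OC)c1O
F3 | step 10 | 2,4-dimethoxybenzoic anhydride | COc1ccc(C(=O)OC(=O)c2ccc(OC)cc2OC)c(OC)c1
F4 | step 10 | 2-(2,4-dimethoxyphenyl)-3,6,7,8-tetramethoxy-4-oxo-4H-chromen-5-yl 2,4-dimethoxybenzoate | COc1ccc(C(=O)Oc2c(OC)c(OC)c(OC)c3oc(-c4ccc(OC)cc4OC)c(OC)c(=O)c23)c(OC)c1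
F5 | step 9 | (2E)-3-(2,4-dimethoxyphenyl)-2,3-dimethoxyprop-2-en-1-ol | COc1ccc(/C(OC)=C(\OC)CO)c(OC)c1
F6 | step 9 | (2E)-3-(2,4-dimethoxyphenyl)-2,3-dimethoxyprop-2-enal | COc1ccc(/C(OC)=C(\OC)C=O)c(OC)c1
F7 | step 9 | 6-[(3E)-4-(2,4-dimethoxyphenyl)-2-hydroxy-3,4-dimethoxybut-3-en-1-yl]-3,4,5-trimethoxy-2H-pyran-2-one (racemic) | COc1ccc(/C(OC)=C(\OC)C(O)Cc2oc(=O)c(OC)c(OC)c2OC)c(OC)c1
F8 | step 6 | methyl 3-chloro-3-(2,4-dimethoxyphenyl)-2-methoxyprop-2-enoate (E/Z mixture) | COC(=O)C(OC)=C(Cl)c1ccc(OC)cc1OC
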